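**Retrosynthesis**
1. Andrographolide (**15**) ⇒ E-selective cross-metathesis of the C12=C13 alkylidene between an allyl-decalin (**9**) and (S)-4-silyloxy-α-methylene-γ-butyrolactone (**13**, from chiral-pool 3-hydroxybutyrolactone).
2. Decalin **9** ⇒ one Ti(III) radical cascade from epoxy-tetraene **8**. Epoxide opening gives the C4 radical, then 6-endo closure forms the C4–C5 bond (ring A) and the C10–C9 bond (ring B). Ti trapping and β-H elimination give C8=C17, and C3 comes from the epoxide.
3. **8** ⇒ Sharpless epoxidation of allylic alcohol **7**. **7** ⇒ two Negishi couplings of three ZACA-derived E-alkenyl iodide/alkyl bromide units (from 4-bromo-1-butyne, allyl bromide and propargyl alcohol).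

**Assumptions:** 4-bromo-1-butyne, propargyl alcohol, allyl bromide and (S)-3-hydroxy-γ-butyrolactone are commercial. Excess alkylzinc tolerates the free allylic OH in Step 5. The C4-epimer formed in Step 7 is separable by chromatography.

---

**Step 1**
Reactants: **1** 4-bromo-1-butyne
Product: **2** (E)-4-bromo-1-iodo-2-methylbut-1-ene
Conditions: Me3Al, Cp2ZrCl2 (cat.), ClCH2CH2Cl, 0→25 °C; then I2, THF, −30 °C
Reagents that add atoms: trimethylaluminium C[Al](C)C (adds the C20 methyl); iodine II (adds I)
Why: Zr-catalysed carboalumination (ZACA) is a syn-methylalumination. Iodinolysis gives the E-trisubstituted alkenyl iodide with Me and I cis, and the alkyl bromide survives.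

**Step 2**
Reactants: **2**
Product: **3** (E)-1-bromo-3-methylhepta-3,6-diene
Conditions: allylzinc bromide (from allyl bromide + Zn), Pd(PPh3)4 (5 mol%), THF, 0→25 °C
Reagents that add atoms: allylzinc bromide C=CC[Zn]Br (adds C11–C13)
Why: Negishi coupling occurs selectively at C(sp2)–I and retains the alkene geometry. This makes the C9–C11 bond and the skipped diene, and the C(sp3)–Br is untouched.

**Step 3**
Reactants: **4** propargyl alcohol
Product: **5** (E)-3-iodo-2-methylprop-2-en-1-ol
Conditions: Me3Al (3 equiv), Cp2ZrCl2 (cat.), CH2Cl2, 0→25 °C; then I2, THF, −30 °C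
Reagents that add atoms: Me3Al C[Al](C)C (adds the C18 methyl); I2 II
Why: ZACA is syn, so Me and I are cis and CH2OH is trans to I. This fixes the E geometry of the future C3=C4 alkene.

**Step 4**
Reactants: **3** (as its alkylzinc) and **2**
Product: **6** (3E,7E)-1-bromo-3,7-dimethylundeca-3,7,10-triene
Conditions: (i) **3**, Zn dust, LiCl, BrCH2CH2Br/TMSCl activation, THF, 50 °C, then decant; (ii) **2**, Pd(PPh3)4 (5 mol%), THF, 25 °C
Reagents that add atoms: none (the zinc reagent is derived from **3**)
Why: Negishi sp3–sp2 coupling with retention forms the C5–C6 bond. Oxidative addition into vinyl iodide is much faster than into the alkyl bromide, so the terminal CH2Br is preserved.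

**Step 5**
Reactants: **6** (as its alkylzinc) and **5**
Product: **7** (2E,6E,10E)-2,6,10-trimethyltetradeca-2,6,10,13-tetraen-1-ol
Conditions: (i) **6**, Zn dust, LiCl, THF, 50 °C, then decant (2.5 equiv); (ii) **5**, Pd(PPh3)4 (5 mol%), THF, 25 °C
Reagents that add atoms: none
Why: A second Negishi coupling forms the C2–C3 bond with retention of geometry, giving the all-E skipped polyene with a free E-allylic alcohol ready for epoxidation.

**Step 6**
Reactants: **7**
Product: **8** [(2R,3R)-3-[(3E,7E)-3,7-dimethylundeca-3,7,10-trien-1-yl]-2-methyloxiran-2-yl]methanol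
Conditions: Ti(OiPr)4 (10 mol%), D-(−)-DET (12 mol%), TBHP, 3 Å MS, CH2Cl2, −20 °C
Reagents that add atoms: tert-butyl hydroperoxide CC(C)(C)OO (source of the epoxide O)
Why: Sharpless asymmetric epoxidation is hydroxyl-directed, so only the allylic alkene reacts. D-(−)-DET sets the (3R,4R) trans-epoxide. C3(R) is the only centre that transmits absolute configuration to the ent-labdane core.

**Step 7**
Reactants: **8**
Product: **9** (1R,4aS,5R,6R,8aS)-5-(hydroxymethyl)-5,8a-dimethyl-2-methylidene-1-(prop-2-en-1-yl)decahydronaphthalen-6-ol
Conditions: Cp2TiCl2 (20 mol%), Mn dust, 2,4,6-collidine, Me3SiCl, THF, 25 °C; then TBAF, THF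
Reagents that add atoms: none (net isomerisation; TMS ethers are removed on work-up)
Why: Proposed new method: Nugent–RajanBabu Ti(III) opening of the epoxide gives the tertiary C4 radical (β-OTMS). It closes 6-endo onto C5=C10 and then onto C9=C8 in a chair–chair array with C3–O equatorial and both alkenes E. The tertiary C8 radical is trapped by Cp2TiCl and β-H eliminated to the exocyclic C8=C17. The closest precedent is the Cp2TiCl-catalysed bicyclisation of epoxyfarnesyl acetate to 3β-hydroxy-8(17)-decalins; the new features are the unsymmetrical C4 terminus (CH3/CH2OTMS), the C9 allyl group and the free terminal alkene. C3 comes from the epoxide; C5, C10 and C9 (trans-decalin, equatorial C11) come from the chair–chair transition state. C4 is planar at the radical stage, so axial versus equatorial CH2O is set only by transition-state preference (about 1:1 expected). The 4-epimer (equatorial CH2OH) is removed chromatographically.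

**Step 8**
Reactants: **10** (S)-3-hydroxy-γ-butyrolactone
Product: **11** (S)-4-(tert-butyldimethylsilyloxy)dihydrofuran-2(3H)-one
Conditions: TBSCl, imidazole, DMF, 0→25 °C
Reagents that add atoms: TBSCl C[Si](C)(C(C)(C)C)Cl (leaves TBS on O)
Why: Silylation of the secondary alcohol; the C14 (S) centre is untouched.

**Step 9**
Reactants: **11**
Product: **12** (4S)-3-[(dimethylamino)methyl]-4-(TBSO)dihydrofuran-2(3H)-one (mainly trans)
Conditions: LiHMDS, THF, −78 °C; then CH2=NMe2+ I−, −78→0 °C
Reagents that add atoms: Eschenmoser's salt C[N+](C)=C.[I-] (leaves CH2NMe2)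
Why: Lactone enolate aminomethylation (Mannich-type). The new α-centre is transient and is destroyed in Step 10.

**Step 10**
Reactants: **12**
Product: **13** (S)-4-(TBSO)-3-methylenedihydrofuran-2(3H)-one
Conditions: MeI, CH2Cl2, 25 °C; then sat. aq. NaHCO3, 0 °C
Reagents that add atoms: none (MeI is lost with NMe3)
Why: Quaternisation then E1cB (Hofmann-type) elimination gives the α-methylene lactone. The ammonium is a far better leaving group than the β-OTBS, so butenolide formation is avoided.

**Step 11**
Reactants: **9** and **13**
Product: **14** TBS-andrographolide (C14-OTBS)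
Conditions: Hoveyda–Grubbs II (10 mol%), 1,4-benzoquinone (10 mol%), **13** (4 equiv, portionwise), CH2Cl2, 40 °C
Reagents that add atoms: none (ethylene is lost)
Why: Ru cross-metathesis joins the terminal alkene of **9** to the 1,1-disubstituted acrylate of **13** to give the trisubstituted α-alkylidene lactone (C12=C13). Reversible metathesis favours the E-isomer, the exocyclic C8=C17 and the free OH groups are tolerated, and benzoquinone suppresses Ru–H isomerisation.

**Step 12**
Reactants: **14**
Product: **15** andrographolide
Conditions: HF·pyridine, THF/pyridine, 0→25 °C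
Reagents that add atoms: none
Why: Mild, non-basic removal of the secondary TBS ether. This avoids E1cB loss of the C14 oxygen and acid-promoted isomerisation of the exocyclic alkene.

---

**Compound list**
1 | 4-bromo-1-butyne | C#CCCBr | starting material
2 | (E)-4-bromo-1-iodo-2-methylbut-1-ene | I/C=C(\C)CCBr | intermediate
3 | (E)-1-bromo-3-methylhepta-3,6-diene | BrCC/C(C)=C/CC=C | intermediate
4 | propargyl alcohol | C#CCO | starting material
5 | (E)-3-iodo-2-methylprop-2-en-1-ol | OC/C(C)=C/I | intermediate
6 | (3E,7E)-1-bromo-3,7-dimethylundeca-3,7,10-triene | BrCC/C(C)=C/CC/C(C)=C/CC=C | intermediate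
7 | (2E,6E,10E)-2,6,10-trimethyltetradeca-2,6,10,13-tetraen-1-ol | OC/C(C)=C/CC/C(C)=C/CC/C(C)=C/CC=C | intermediate
8 | (2R,3R)-epoxy alcohol | OC[C@@]1(C)O[C@@H]1CC/C(C)=C/CC/C(C)=C/CC=C | intermediate
9 | allyl-decalin diol | C=C1CC[C@@H]2[C@](C)(CO)[C@H](O)CC[C@@]2(C)[C@@H]1CC=C | intermediate
10 | (S)-3-hydroxy-γ-butyrolactone | O=C1C[C@H](O)CO1 | starting material
11 | (S)-4-TBSO-lactone | O=C1C[C@H](O[Si](C)(C)C(C)(C)C)CO1 | intermediate
12 | 3-(dimethylaminomethyl)-4-TBSO-lactone | CN(C)CC1C(=O)OC[C@H]1O[Si](C)(C)C(C)(C)C | intermediate
13 | (S)-4-TBSO-3-methylene-lactone | C=C1C(=O)OC[C@H]1O[Si](C)(C)C(C)(C)C | intermediate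
14 | TBS-andrographolide | C=C1CC[C@@H]2[C@](C)(CO)[C@H](O)CC[C@@]2(C)[C@@H]1C/C=C1/C(=O)OC[C@H]1O[Si](C)(C)C(C)(C)C | intermediate
15 | andrographolide | C=C1CC[C@@H]2[C@](C)(CO)[C@H](O)CC[C@@]2(C)[C@@H]1C/C=C1/C(=O)OC[C@H]1O | target

**Total steps:** 12. **Longest linear sequence:** 8 (Steps 1, 2, 4, 5, 6, 7, 11, 12).

**Three steps most likely to fail**
1. **Step 7 (Ti(III) cascade).** The C4 diastereoselectivity is poor because C4 is a planar radical, and the yield is modest. Fallback: an epoxide-initiated cationic (Lewis-acid) polyene cyclisation of **8**, using the E- or Z-allylic alcohol geometry needed to place CH2O axial. Backside opening at C4 is stereospecific, so C4 is set by the epoxide rather than by radical-stage preference.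
2. **Step 11 (cross-metathesis).** Yield, E/Z ratio or isomerisation of the exocyclic alkene may be poor. Fallback: selective oxidative cleavage of the monosubstituted alkene of **9** (OsO4/NaIO4) to the C12 aldehyde. Then aldol addition of the lithium enolate of **11** and MsCl/DBU dehydration, which also skips Steps 9–10.
3. **Steps 9–10 (α-methylenation).** The β-silyloxy lactone enolate may eliminate to the butenolide. Fallback: prepare **13** by an asymmetric Morita–Baylis–Hillman reaction of methyl acrylate with benzyloxyacetaldehyde, followed by debenzylation, lactonisation and silylation.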